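## The problem

CNP0086623.4 (34) is a 12-membered dilactone in which two different benzoate units are joined head to tail. Ring A is a 2,4-dihydroxy-3-methoxybenzoate with one aromatic hydrogen (C5); ring B is its fully substituted 5'-hydroxy counterpart; each ring carries a 1,2-dioxygenated propyl chain at C6 (C6'). The ring A carboxyl esterifies O-2' of the ring B chain (the "A-ester") and the ring B carboxyl esterifies O-2 of the ring A chain (the "B-ester"), while both benzylic hydroxyls (O-1, O-1') stay free. There are four stereocentres, and the two chains are diastereomers: (1R,2S), anti, on ring A and (1'R,2'R), syn, on ring B. Within a chain the methyl carbinol can direct the benzylic centre by 1,2-induction, but the chains cannot control each other, so the syn/anti difference must be made deliberately. Both ester carbonyls belong to di-ortho-substituted benzoic acids, which resist acyl transfer to a secondary alcohol. Every chain hydroxyl sits beside a carbonyl on its own ring (a free O-2 can close to a 3,4-dihydroisocoumarin, a free O-1 to a phthalide), so unmasking and the final deprotection of five phenols and two benzylic alcohols must stay near neutral and non-oxidising. What makes the key step possible is that ring A atoms C2 (OH), C3 (OMe), C4 (OH) and C5 (H) map onto a 1,1,2,3-tetraoxygenated butadiene and C1 (carboxyl) plus C6 (chain) onto a 4-oxygenated 2-ynoate; ring B differs only by an oxygen on the diene terminus (C5').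

## Retrosynthesis

**Unmasking (34 from 33).** The last disconnection cuts seven O–C bonds: five aryl benzyl ethers and two benzyloxymethyl (BOM) ethers on O-1 and O-1'. One neutral hydrogenolysis removes all of them. Silyl or acetal groups on the benzylic oxygens would need fluoride or acid at the end, which invite phthalide formation. The forward reaction must spare the substrate's own benzylic C–O bonds.

**A-ester, alkyl–oxygen bond O–C2' (33 from 32).** The macrocycle is opened at the bond between the ester oxygen and C2' of the ring B chain, not at the acyl–oxygen bond. The forward reaction is then a Mitsunobu alkylation of the ring A carboxylate, so the hindered acid is never activated. The inversion turns a (2'S) centre into the required (2'R), so both chains can come from the same (4R,5S) building block. Seco acid 32 is acyclic; the step must close a 12-membered ring with clean inversion.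

**Ring B, bonds C1'–C2' and C5'–C6' (32 via 31 and 30 from 29; 29 from 21 and 26).** Ring B is taken apart into ynoate 21 and the benzyloxy-substituted diene 26, the same cycloaddition as the key step. Oxidising C5' of a ring-A-type arene late would be the neighbouring cut, but it puts an oxidation next to electron-rich phenols. Making ring B as a separate benzoate would require acyl transfer from a hindered acid. In 21 the future ring B carbonyl is already esterified to O-2.

**B-ester, acyl–oxygen bond at the alkyne stage (21 from 19 and 20).** While the carbonyl still belongs to an ynoic acid, the B-ester is an ordinary carbodiimide coupling with retention at C2. This gives ring A alcohol 19 and ynoic acid 20.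

**Ring A, bonds C1–C2 and C5–C6 (19 via 18 from 17; 17 from 8 and 14).** This is the key disconnection: ynoate 8 supplies C1, C6, the carboxyl and the complete, differentially protected chain; diene 14 supplies C2–C5 with all three oxygens. Aromatic substitution on a preformed resorcinol would have to differentiate C3, C5 and C6; the cycloaddition needs only regiocontrol, which the polarity of both partners provides.

**Chain, bond C3–C4 of the hexynoate (8 and 20 from 7; 7 from 4 and 5; 4 from 2 and 1).** Ynoate 8 is the BOM ether of alcohol 7, and acid 20 is the hydrolysis product of 8, so one compound serves both halves. Alcohol 7 comes from addition of lithiated allyl propiolate 5 to silyl-protected (S)-lactaldehyde 4. The bulky silyl ether is chosen for Felkin–Anh (anti) induction, and 4 comes from ethyl (S)-lactate 1 via 2.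

**Dienes (14 from 12 from 11 from 9; 26 from 24 from 23 from 9).** Both dienes are double silyl enol ethers of 2-methoxy-3-oxo esters. Each keto ester comes from C-acylation of an alkali-metal enolate of methyl methoxyacetate 9: the lithium enolate 10 with acetyl chloride gives 11, and the sodium enolate 22 with benzyloxyacetyl chloride gives 23.

## Roads not taken

**Alternative 1:** Aryne three-component coupling on ring A.
- **Cut:** the C6–chain and C1–carboxyl bonds.
- **Forward key step:** the aryne from symmetric bromide A1 (generated with a hindered lithium amide) takes up an (E)-propenyl Grignard reagent at C6, and the arylmagnesium left at C1 is carboxylated to acid A2.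
- **Merits:** this reaches the ring A substitution pattern from a simple arene in one flask, without moisture-sensitive dienes or hot cycloadditions. In arene step count it is better than the chosen plan, which needs eight steps to reach 17.
- **Weak points:** the chain still has to be oxidised. Asymmetric dihydroxylation of the (E)-alkene gives only the syn diol, which fits ring B, whereas ring A needs anti. The diol is generated ortho to a carboxyl, so it lactonises and emerges with undifferentiated hydroxyls. Ring B would need a second, unsymmetrical bromide. The methoxymethyl ethers need acid at the end.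
- **Comparison:** against the shorter arene synthesis, the chosen plan brings both stereocentres and the O-1/O-2 differentiation into the ring-forming step, and makes both diastereomeric chains from one lactate-derived ynoate by pairing retention with inversion.

**Alternative 2:** Carbonylative macrolactonisation at the B-ester.
- **Cut:** the aryl–carbonyl and carbonyl–oxygen bonds of the B-ester.
- **Forward key step:** zerovalent palladium inserts into aryl iodide A3, carbonyl insertion gives an aroylpalladium, and O-2 captures it to close protected dilactone A4.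
- **Merits:** no hindered benzoic acid is ever activated, retention at C2 is automatic, and ring B carries no carboxyl before ring closure, so its chain cannot lactonise. On that last point it is as good as or better than the chosen plan.
- **Weak points:** oxidative addition must occur at an iodide flanked by a benzyl ether and a branched chain on an electron-rich ring. A hindered secondary alcohol must then capture the acylmetal in a 12-membered closure, in competition with intermolecular capture and reduction. The A-ester still has to be made conventionally, and the benzylic silyl ethers need fluoride or acid at the end.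
- **Comparison:** the chosen plan sets against it a ring B built after its carbonyl is already esterified, a cycloaddition type with precedent on ynoates, a ring closure by the standard method for hindered benzoates, and a neutral final hydrogenolysis.

**Alternative 3:** Squarate ring expansion for ring B.
- **Cut:** ring B is opened at the C5'–C6' bond back to 4-alkenyl-4-hydroxycyclobutenone A5.
- **Forward key step:** thermolysis opens A5 to a dienylketene, and six-electron closure with tautomerisation gives hydroquinone A6.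
- **Merits:** the thermolysis is neutral and regiospecific, and it delivers four ring oxygens and the intact syn (4R,5R) chain of ring B directly. In that respect it is better than the chosen plan, which reaches the syn chain only through a late inversion.
- **Weak points:** A6 lacks the carboxyl, which would have to be forced into the last free position of an air-sensitive hydroquinone beside the chain. A6 has two adjacent methoxy groups where the target has one methoxy and one hydroxyl, so a selective demethylation is needed. The acetonide leaves O-1' and O-2' undifferentiated, and the method does not address ring A, which lacks the para oxygen.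
- **Comparison:** the chosen plan sets against it one reaction type and one chiral building block for both rings, a carboxyl that is part of the dienophile, and an oxygenation pattern fixed exactly by the diene.

Key step: step 8

Assumption: allyl propiolate (5) is treated as a catalogue compound; otherwise it is one esterification away from propiolic acid.

Conventions: ring A carbons C1–C6 (C1 carboxyl, C6 chain), ring B primed; chain atoms C1/O-1 (benzylic) and C2/O-2 (methyl carbinol); TBS = tert-butyldimethylsilyl, TMS = trimethylsilyl, BOM = benzyloxymethyl, Bn = benzyl.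

## Route

Step 1
Reactants: 1 ethyl (S)-lactate [ethyl (2S)-2-hydroxypropanoate]
Product: 2 ethyl (2S)-2-(tert-butyldimethylsilyloxy)propanoate
Conditions: TBSCl, imidazole, DMF, 0 to 23 °C
Reagents that add atoms: tert-butyldimethylsilyl chloride, CC(C)(C)[Si](C)(C)Cl
Why: Routine imidazole-promoted silylation of a secondary alcohol; the bulky, non-chelating silyl ether later enforces Felkin–Anh addition, and the α-centre is not enolised.

Step 2
Reactants: 2 ethyl (2S)-2-(tert-butyldimethylsilyloxy)propanoate
Product: 4 (2S)-2-(tert-butyldimethylsilyloxy)propanal, via aluminium hemiacetal 3 (not isolated)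
Conditions: iBu2AlH (DIBAL-H), CH2Cl2, −78 °C; aq. potassium sodium tartrate
Reagents that add atoms: none
Why: Partial reduction of an ester; the tetrahedral aluminium hemiacetal 3 survives at −78 °C and releases the aldehyde only on work-up, so over-reduction is avoided. The aldehyde is used at once to protect the α-centre.

Step 3
Reactants: 5 allyl propiolate (prop-2-enyl prop-2-ynoate); 4 (2S)-2-(tert-butyldimethylsilyloxy)propanal
Product: 7 allyl (4R,5S)-5-(tert-butyldimethylsilyloxy)-4-hydroxyhex-2-ynoate, via allyl 3-lithiopropiolate 6 (not isolated)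
Conditions: 5, LiN(SiMe3)2, THF, −78 °C; then 4, −78 °C; AcOH quench at −78 °C
Reagents that add atoms: none
Why: 1,2-Addition of a lithium acetylide to an α-silyloxy aldehyde; under the polar Felkin–Anh model the nucleophile enters anti to the non-chelating silyloxy group, which should favour the 4,5-anti (4R) alcohol. The minor epimer is removed by chromatography, and the cold acidic quench prevents base-induced isomerisation of the γ-hydroxy ynoate.

Step 4
Reactants: 7 allyl (4R,5S)-5-(tert-butyldimethylsilyloxy)-4-hydroxyhex-2-ynoate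
Product: 8 allyl (4R,5S)-4-(benzyloxymethoxy)-5-(tert-butyldimethylsilyloxy)hex-2-ynoate
Conditions: BOMCl, iPr2NEt, Bu4NI (cat.), CH2Cl2, 0 to 23 °C
Reagents that add atoms: benzyl chloromethyl ether, ClCOCc1ccccc1
Why: Standard alkoxymethylation of a secondary alcohol with a hindered amine base, which does not trigger the amine-catalysed redox isomerisation of γ-hydroxy ynoates. BOM is orthogonal to the silyl ether and is removed by the final hydrogenolysis.

Step 5
Reactants: 9 methyl methoxyacetate
Product: 11 methyl 2-methoxy-3-oxobutanoate (racemic), via lithium enolate 10 (not isolated)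
Conditions: LiN(SiMe3)2 (2.1 equiv), THF, −78 °C; AcCl; then 1 M HCl
Reagents that add atoms: acetyl chloride, CC(=O)Cl
Why: Crossed Claisen-type C-acylation of an ester enolate with an acid chloride; the second equivalent of base absorbs the more acidic β-keto ester as it forms.

Step 6
Reactants: 11 methyl 2-methoxy-3-oxobutanoate
Product: 12 methyl 2-methoxy-3-(trimethylsilyloxy)but-2-enoate (E/Z mixture)
Conditions: TMSCl, Et3N, hexane, 23 °C
Reagents that add atoms: chlorotrimethylsilane, C[Si](C)(C)Cl
Why: O-Silylation of the β-keto ester enol toward the doubly activated C2, the standard first stage in making 1,3-bis(silyloxy)dienes.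

Step 7
Reactants: 12 methyl 2-methoxy-3-(trimethylsilyloxy)but-2-enoate
Product: 14 1,2-dimethoxy-1,3-bis(trimethylsilyloxy)buta-1,3-diene (isomer mixture at C1=C2), via lithium dienolate 13 (not isolated)
Conditions: LiN(iPr)2 (LDA), THF, −78 °C; TMSCl, −78 to 0 °C; non-aqueous work-up
Reagents that add atoms: chlorotrimethylsilane, C[Si](C)(C)Cl
Why: γ-Deprotonation of the silyloxy enoate and O-silylation of the dienolate, the usual route to 1-alkoxy-1,3-bis(silyloxy)butadienes; the diene is moisture-sensitive and is used directly.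

Step 8
Reactants: 8 allyl (4R,5S)-4-(benzyloxymethoxy)-5-(tert-butyldimethylsilyloxy)hex-2-ynoate; 14 1,2-dimethoxy-1,3-bis(trimethylsilyloxy)buta-1,3-diene
Product: 17 allyl 6-[(1R,2S)-1-(benzyloxymethoxy)-2-(tert-butyldimethylsilyloxy)propyl]-2,4-dihydroxy-3-methoxybenzoate, via cyclohexadiene cycloadduct 15 (not isolated), via aryl trimethylsilyl ether 16 (not isolated)
Conditions: 14 (excess), toluene, 110 °C, sealed tube; then 0.5 M HCl, THF, 0 °C
Reagents that add atoms: none
Why: This is a normal-electron-demand Diels–Alder reaction of a vinylketene silyl acetal with an acetylenic ester, the known route from 1-alkoxy-1,3-bis(silyloxy)butadienes and 2-ynoates to 2,4-dihydroxybenzoates. The cycloaddition is concerted but strongly asynchronous: the CH2 terminus of 14, where the donors at C1 and C3 reinforce each other, bonds to the β-carbon of 8 (ring A bond C5–C6) and the ketene-acetal carbon to the α-carbon (bond C1–C2), so ring A closes in one suprafacial [4+2] event. Cycloadduct 15 holds a mixed methyl silyl ketal at the future C2 and a CH2 at the future C5; loss of methoxytrimethylsilane and enolisation aromatise it to 16, and dilute acid cleaves the remaining aryl silyl ether. No stereocentre is created, and the two chain centres are untouched because the propargylic carbon cannot enolise under neutral heating. The only selectivity needed is regiochemical (ester beside the new C2 phenol, chain beside C5–H), and the matched polarity of diene and ynoate secures it; the 2-methoxy group weakens but should not reverse the preference. The TBS and BOM ethers and the allyl ester tolerate the heat and the brief cold acid, and excess 14 offsets its lability.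

Step 9
Reactants: 17 allyl 6-[(1R,2S)-1-(benzyloxymethoxy)-2-(tert-butyldimethylsilyloxy)propyl]-2,4-dihydroxy-3-methoxybenzoate
Product: 18 allyl 2,4-bis(benzyloxy)-6-[(1R,2S)-1-(benzyloxymethoxy)-2-(tert-butyldimethylsilyloxy)propyl]-3-methoxybenzoate
Conditions: BnBr, K2CO3, Bu4NI (cat.), DMF, 50 °C
Reagents that add atoms: benzyl bromide, BrCc1ccccc1
Why: Williamson etherification of both phenols; the hydrogen-bonded 2-hydroxyl needs excess reagent and warming, which the silyl ether and allyl ester tolerate.

Step 10
Reactants: 18 allyl 2,4-bis(benzyloxy)-6-[(1R,2S)-1-(benzyloxymethoxy)-2-(tert-butyldimethylsilyloxy)propyl]-3-methoxybenzoate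
Product: 19 allyl 2,4-bis(benzyloxy)-6-[(1R,2S)-1-(benzyloxymethoxy)-2-hydroxypropyl]-3-methoxybenzoate
Conditions: HF·pyridine, pyridine, THF, 0 to 23 °C
Reagents that add atoms: none
Why: Buffered fluoride cleavage of a secondary silyl ether; the medium never generates the alkoxide, which would close onto the ortho ester to a dihydroisocoumarin. Alcohol 19 is carried forward without storage.

Step 11
Reactants: 8 allyl (4R,5S)-4-(benzyloxymethoxy)-5-(tert-butyldimethylsilyloxy)hex-2-ynoate
Product: 20 (4R,5S)-4-(benzyloxymethoxy)-5-(tert-butyldimethylsilyloxy)hex-2-ynoic acid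
Conditions: LiOH, THF–H2O, 0 °C; then 1 M HCl to pH 3
Reagents that add atoms: lithium hydroxide, [Li+].[OH-]
Why: Saponification of an alkynoate ester is fast at 0 °C, and the silyl and BOM ethers are stable to cold hydroxide.

Step 12
Reactants: 19 allyl 2,4-bis(benzyloxy)-6-[(1R,2S)-1-(benzyloxymethoxy)-2-hydroxypropyl]-3-methoxybenzoate; 20 (4R,5S)-4-(benzyloxymethoxy)-5-(tert-butyldimethylsilyloxy)hex-2-ynoic acid
Product: 21 (1R,2S)-1-[2-(allyloxycarbonyl)-3,5-bis(benzyloxy)-4-methoxyphenyl]-1-(benzyloxymethoxy)propan-2-yl (4R,5S)-4-(benzyloxymethoxy)-5-(tert-butyldimethylsilyloxy)hex-2-ynoate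
Conditions: DCC, DMAP (cat.), CH2Cl2, −20 to 0 °C
Reagents that add atoms: none
Why: Steglich esterification with an unhindered sp-bound carboxylic acid installs the future B-ester with retention at C2 before ring B exists. Low temperature and catalytic DMAP keep conjugate addition to the ynoate and lactonisation of 19 behind acylation.

Step 13
Reactants: 9 methyl methoxyacetate
Product: 23 methyl 4-(benzyloxy)-2-methoxy-3-oxobutanoate (racemic), via sodium enolate 22 (not isolated)
Conditions: NaN(SiMe3)2 (2.1 equiv), THF, −78 °C; BnOCH2COCl, −78 °C; then 1 M HCl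
Reagents that add atoms: benzyloxyacetyl chloride, O=C(Cl)COCc1ccccc1
Why: Crossed Claisen-type C-acylation of an ester enolate with the acid chloride that carries the future C5' oxygen; the second equivalent of base absorbs the β-keto ester as it forms. The sodium enolate is used here as the more nucleophilic counter-ion form, because this α-alkoxy acid chloride is prone to dehydrochlorination to benzyloxyketene and should be consumed by C-acylation as fast as possible at −78 °C.

Step 14
Reactants: 23 methyl 4-(benzyloxy)-2-methoxy-3-oxobutanoate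
Product: 24 methyl 4-(benzyloxy)-2-methoxy-3-(trimethylsilyloxy)but-2-enoate (E/Z mixture)
Conditions: TMSCl, Et3N, hexane, 23 °C
Reagents that add atoms: chlorotrimethylsilane, C[Si](C)(C)Cl
Why: Enol silylation toward the doubly activated C2, as in step 6.

Step 15
Reactants: 24 methyl 4-(benzyloxy)-2-methoxy-3-(trimethylsilyloxy)but-2-enoate
Product: 26 4-(benzyloxy)-1,2-dimethoxy-1,3-bis(trimethylsilyloxy)buta-1,3-diene (isomer mixture), via lithium dienolate 25 (not isolated)
Conditions: LiN(iPr)2 (LDA), THF, −78 °C; TMSCl, −78 to 0 °C; non-aqueous work-up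
Reagents that add atoms: chlorotrimethylsilane, C[Si](C)(C)Cl
Why: γ-Deprotonation at the benzyloxymethylene and O-silylation, as in step 7; the (3Z) isomer, with benzyloxy pointing outward, is the one able to adopt the s-cis conformation.

Step 16
Reactants: 21 ynoate ester (as named in step 12); 26 4-(benzyloxy)-1,2-dimethoxy-1,3-bis(trimethylsilyloxy)buta-1,3-diene
Product: 29 (1R,2S)-1-[2-(allyloxycarbonyl)-3,5-bis(benzyloxy)-4-methoxyphenyl]-1-(benzyloxymethoxy)propan-2-yl 5-(benzyloxy)-6-[(1R,2S)-1-(benzyloxymethoxy)-2-(tert-butyldimethylsilyloxy)propyl]-2,4-dihydroxy-3-methoxybenzoate, via cyclohexadiene cycloadduct 27 (not isolated), via aryl trimethylsilyl ether 28 (not isolated)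
Conditions: 26 (excess), toluene, 110 °C, sealed tube; then 0.5 M HCl, THF, 0 °C
Reagents that add atoms: none
Why: The same Diels–Alder and aromatisation as step 8: the CH(OBn) terminus bonds to the ynoate β-carbon (C5'–C6') and the ketene-acetal carbon to the α-carbon (C1'–C2'). Only the ketal carbon can shed a leaving group, so aromatisation keeps the benzyloxy group and gives ring B with every oxygen in place and the hindered B-ester already formed.

Step 17
Reactants: 29 ring B resorcylate (as named in step 16)
Product: 30 (1R,2S)-1-[2-(allyloxycarbonyl)-3,5-bis(benzyloxy)-4-methoxyphenyl]-1-(benzyloxymethoxy)propan-2-yl 2,4,5-tris(benzyloxy)-6-[(1R,2S)-1-(benzyloxymethoxy)-2-(tert-butyldimethylsilyloxy)propyl]-3-methoxybenzoate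
Conditions: BnBr, K2CO3, Bu4NI (cat.), DMF, 40 °C
Reagents that add atoms: benzyl bromide, BrCc1ccccc1
Why: Williamson etherification of the two remaining phenols, so that no acidic hydroxyl competes in the Mitsunobu ring closure.

Step 18
Reactants: 30 fully benzylated diester (as named in step 17)
Product: 31 2,4-bis(benzyloxy)-6-[(1R,2S)-1-(benzyloxymethoxy)-2-{2,4,5-tris(benzyloxy)-6-[(1R,2S)-1-(benzyloxymethoxy)-2-(tert-butyldimethylsilyloxy)propyl]-3-methoxybenzoyloxy}propyl]-3-methoxybenzoic acid
Conditions: Pd(PPh3)4 (cat.), morpholine, THF, 23 °C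
Reagents that add atoms: none
Why: Zerovalent-palladium-catalysed allyl transfer to morpholine (Tsuji–Trost type) breaks the O–allyl bond, so hindrance at the acyl carbon is irrelevant and the secondary-alkyl B-ester and all ethers are untouched.

Step 19
Reactants: 31 ring A acid (as named in step 18)
Product: 32 2,4-bis(benzyloxy)-6-[(1R,2S)-1-(benzyloxymethoxy)-2-{2,4,5-tris(benzyloxy)-6-[(1R,2S)-1-(benzyloxymethoxy)-2-hydroxypropyl]-3-methoxybenzoyloxy}propyl]-3-methoxybenzoic acid (seco acid)
Conditions: HF·pyridine, pyridine, THF, 0 to 23 °C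
Reagents that add atoms: none
Why: Buffered fluoride desilylation frees O-2' without forming an alkoxide beside the B-ester carbonyl; the seco acid is used directly.

Step 20
Reactants: 32 seco acid (as named in step 19)
Product: 33 protected dilactone: 34 carrying benzyl ethers on O-2, O-4, O-2', O-4' and O-5' and benzyloxymethyl ethers on O-1 and O-1', chains (1R,2S) on ring A and (1'R,2'R) on ring B
Conditions: PPh3, DIAD, toluene, high dilution, 0 to 23 °C (slow addition of 32 to the preformed betaine)
Reagents that add atoms: none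
Why: Mitsunobu macrolactonisation, the standard closure for di-ortho-substituted benzoic acids: the ring A carboxylate displaces the alkoxyphosphonium at C2' in an SN2 step. This closes the 12-membered ring and inverts the centre from (2'S) to (2'R), which sets the last stereocentre of the target.

Step 21
Reactants: 33 protected dilactone (as described in step 20)
Product: 34 CNP0086623.4
Conditions: H2 (1 atm), Pd/C (palladium on carbon), EtOAc–MeOH, 23 °C
Reagents that add atoms: none
Why: Hydrogenolysis cleaves the five aryl benzyl ethers and the two BOM ethers, whose hemiformals lose formaldehyde. The neutral medium should leave the dilactone and the newly freed benzylic hydroxyls undisturbed, and the substrate's own secondary benzylic C–O bonds are hindered and flanked by ester carbonyls.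

## Compound list

1 | ethyl (S)-lactate | CCOC(=O)[C@H](C)O | starting material
2 | ethyl (2S)-2-(tert-butyldimethylsilyloxy)propanoate | CCOC(=O)[C@H](C)O[Si](C)(C)C(C)(C)C | intermediate
3 | diisobutylaluminium hemiacetal of 2 (epimer mixture at the acetal carbon) | CCOC(O[Al](CC(C)C)CC(C)C)[C@H](C)O[Si](C)(C)C(C)(C)C | intermediate
4 | (2S)-2-(tert-butyldimethylsilyloxy)propanal | O=C[C@H](C)O[Si](C)(C)C(C)(C)C | intermediate
5 | allyl propiolate | C#CC(=O)OCC=C | starting material
6 | allyl 3-lithiopropiolate | [Li]C#CC(=O)OCC=C | intermediate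
7 | allyl (4R,5S)-5-(tert-butyldimethylsilyloxy)-4-hydroxyhex-2-ynoate | C[C@H](O[Si](C)(C)C(C)(C)C)[C@H](O)C#CC(=O)OCC=C | intermediate
8 | allyl (4R,5S)-4-(benzyloxymethoxy)-5-(tert-butyldimethylsilyloxy)hex-2-ynoate | C[C@H](O[Si](C)(C)C(C)(C)C)[C@H](OCOCc1ccccc1)C#CC(=O)OCC=C | intermediate
9 | methyl methoxyacetate | COCC(=O)OC | starting material
10 | lithium enolate of methyl methoxyacetate | COC=C(OC)O[Li] | intermediate
11 | methyl 2-methoxy-3-oxobutanoate (racemic) | COC(=O)C(OC)C(C)=O | intermediate
12 | methyl 2-methoxy-3-(trimethylsilyloxy)but-2-enoate (E/Z mixture) | COC(=O)C(OC)=C(C)O[Si](C)(C)C | intermediate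
13 | lithium dienolate of 12 | C=C(O[Si](C)(C)C)C(OC)=C(OC)O[Li] | intermediate
14 | 1,2-dimethoxy-1,3-bis(trimethylsilyloxy)buta-1,3-diene (isomer mixture) | C=C(O[Si](C)(C)C)C(OC)=C(OC)O[Si](C)(C)C | intermediate
15 | allyl 2-[(1R,2S)-1-(benzyloxymethoxy)-2-(tert-butyldimethylsilyloxy)propyl]-5,6-dimethoxy-4,6-bis(trimethylsilyloxy)cyclohexa-1,4-diene-1-carboxylate (epimer mixture at C6) | C[C@H](O[Si](C)(C)C(C)(C)C)[C@H](OCOCc1ccccc1)C1=C(C(=O)OCC=C)C(OC)(O[Si](C)(C)C)C(OC)=C(O[Si](C)(C)C)C1 | intermediate
16 | allyl 6-[(1R,2S)-1-(benzyloxymethoxy)-2-(tert-butyldimethylsilyloxy)propyl]-2-hydroxy-3-methoxy-4-(trimethylsilyloxy)benzoate | C[C@H](O[Si](C)(C)C(C)(C)C)[C@H](OCOCc1ccccc1)c1cc(O[Si](C)(C)C)c(OC)c(O)c1C(=O)OCC=C | intermediate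
17 | allyl 6-[(1R,2S)-1-(benzyloxymethoxy)-2-(tert-butyldimethylsilyloxy)propyl]-2,4-dihydroxy-3-methoxybenzoate | C[C@H](O[Si](C)(C)C(C)(C)C)[C@H](OCOCc1ccccc1)c1cc(O)c(OC)c(O)c1C(=O)OCC=C | intermediate
18 | allyl 2,4-bis(benzyloxy)-6-[(1R,2S)-1-(benzyloxymethoxy)-2-(tert-butyldimethylsilyloxy)propyl]-3-methoxybenzoate | C[C@H](O[Si](C)(C)C(C)(C)C)[C@H](OCOCc1ccccc1)c1cc(OCc2ccccc2)c(OC)c(OCc2ccccc2)c1C(=O)OCC=C | intermediate
19 | allyl 2,4-bis(benzyloxy)-6-[(1R,2S)-1-(benzyloxymethoxy)-2-hydroxypropyl]-3-methoxybenzoate | C[C@H](O)[C@H](OCOCc1ccccc1)c1cc(OCc2ccccc2)c(OC)c(OCc2ccccc2)c1C(=O)OCC=C | intermediate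
20 | (4R,5S)-4-(benzyloxymethoxy)-5-(tert-butyldimethylsilyloxy)hex-2-ynoic acid | C[C@H](O[Si](C)(C)C(C)(C)C)[C@H](OCOCc1ccccc1)C#CC(=O)O | intermediate
21 | (1R,2S)-1-[2-(allyloxycarbonyl)-3,5-bis(benzyloxy)-4-methoxyphenyl]-1-(benzyloxymethoxy)propan-2-yl (4R,5S)-4-(benzyloxymethoxy)-5-(tert-butyldimethylsilyloxy)hex-2-ynoate | C[C@H](O[Si](C)(C)C(C)(C)C)[C@H](OCOCc1ccccc1)C#CC(=O)O[C@@H](C)[C@H](OCOCc1ccccc1)c1cc(OCc2ccccc2)c(OC)c(OCc2ccccc2)c1C(=O)OCC=C | intermediate
22 | sodium enolate of methyl methoxyacetate | COC=C(OC)O[Na] | intermediate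
23 | methyl 4-(benzyloxy)-2-methoxy-3-oxobutanoate (racemic) | COC(=O)C(OC)C(=O)COCc1ccccc1 | intermediate
24 | methyl 4-(benzyloxy)-2-methoxy-3-(trimethylsilyloxy)but-2-enoate (E/Z mixture) | COC(=O)C(OC)=C(COCc1ccccc1)O[Si](C)(C)C | intermediate
25 | lithium dienolate of 24 | [Li]OC(OC)=C(OC)C(O[Si](C)(C)C)=COCc1ccccc1 | intermediate
26 | 4-(benzyloxy)-1,2-dimethoxy-1,3-bis(trimethylsilyloxy)buta-1,3-diene (isomer mixture) | C[Si](C)(C)OC(OC)=C(OC)C(O[Si](C)(C)C)=COCc1ccccc1 | intermediate
27 | cyclohexa-1,4-diene cycloadduct of 21 and 26 (ring B precursor; 3-benzyloxy, 5,6-dimethoxy, 4,6-bis(trimethylsilyloxy); epimer mixture at the two new sp3 carbons) | C[C@H](O[Si](C)(C)C(C)(C)C)[C@H](OCOCc1ccccc1)C1=C(C(=O)O[C@@H](C)[C@H](OCOCc2ccccc2)c2cc(OCc3ccccc3)c(OC)c(OCc3ccccc3)c2C(=O)OCC=C)C(OC)(O[Si](C)(C)C)C(OC)=C(O[Si](C)(C)C)C1OCc1ccccc1 | intermediate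
28 | 4'-O-trimethylsilyl ether of 29 | C[C@H](O[Si](C)(C)C(C)(C)C)[C@H](OCOCc1ccccc1)c1c(OCc2ccccc2)c(O[Si](C)(C)C)c(OC)c(O)c1C(=O)O[C@@H](C)[C@H](OCOCc1ccccc1)c1cc(OCc2ccccc2)c(OC)c(OCc2ccccc2)c1C(=O)OCC=C | intermediate
29 | (1R,2S)-1-[2-(allyloxycarbonyl)-3,5-bis(benzyloxy)-4-methoxyphenyl]-1-(benzyloxymethoxy)propan-2-yl 5-(benzyloxy)-6-[(1R,2S)-1-(benzyloxymethoxy)-2-(tert-butyldimethylsilyloxy)propyl]-2,4-dihydroxy-3-methoxybenzoate | C[C@H](O[Si](C)(C)C(C)(C)C)[C@H](OCOCc1ccccc1)c1c(OCc2ccccc2)c(O)c(OC)c(O)c1C(=O)O[C@@H](C)[C@H](OCOCc1ccccc1)c1cc(OCc2ccccc2)c(OC)c(OCc2ccccc2)c1C(=O)OCC=C | intermediate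
30 | (1R,2S)-1-[2-(allyloxycarbonyl)-3,5-bis(benzyloxy)-4-methoxyphenyl]-1-(benzyloxymethoxy)propan-2-yl 2,4,5-tris(benzyloxy)-6-[(1R,2S)-1-(benzyloxymethoxy)-2-(tert-butyldimethylsilyloxy)propyl]-3-methoxybenzoate | C[C@H](O[Si](C)(C)C(C)(C)C)[C@H](OCOCc1ccccc1)c1c(OCc2ccccc2)c(OCc2ccccc2)c(OC)c(OCc2ccccc2)c1C(=O)O[C@@H](C)[C@H](OCOCc1ccccc1)c1cc(OCc2ccccc2)c(OC)c(OCc2ccccc2)c1C(=O)OCC=C | intermediate
31 | 2,4-bis(benzyloxy)-6-[(1R,2S)-1-(benzyloxymethoxy)-2-{2,4,5-tris(benzyloxy)-6-[(1R,2S)-1-(benzyloxymethoxy)-2-(tert-butyldimethylsilyloxy)propyl]-3-methoxybenzoyloxy}propyl]-3-methoxybenzoic acid | C[C@H](O[Si](C)(C)C(C)(C)C)[C@H](OCOCc1ccccc1)c1c(OCc2ccccc2)c(OCc2ccccc2)c(OC)c(OCc2ccccc2)c1C(=O)O[C@@H](C)[C@H](OCOCc1ccccc1)c1cc(OCc2ccccc2)c(OC)c(OCc2ccccc2)c1C(=O)O | intermediate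
32 | 2,4-bis(benzyloxy)-6-[(1R,2S)-1-(benzyloxymethoxy)-2-{2,4,5-tris(benzyloxy)-6-[(1R,2S)-1-(benzyloxymethoxy)-2-hydroxypropyl]-3-methoxybenzoyloxy}propyl]-3-methoxybenzoic acid (seco acid) | C[C@H](O)[C@H](OCOCc1ccccc1)c1c(OCc2ccccc2)c(OCc2ccccc2)c(OC)c(OCc2ccccc2)c1C(=O)O[C@@H](C)[C@H](OCOCc1ccccc1)c1cc(OCc2ccccc2)c(OC)c(OCc2ccccc2)c1C(=O)O | intermediate
33 | protected dilactone: 34 with benzyl ethers on O-2, O-4, O-2', O-4', O-5' and benzyloxymethyl ethers on O-1 and O-1'; chains (1R,2S) on ring A, (1'R,2'R) on ring B | COc1c(OCc3ccccc3)cc2c(c1OCc4ccccc4)C(=O)O[C@H](C)[C@H](OCOCc5ccccc5)c1c(OCc3ccccc3)c(OCc3ccccc3)c(OC)c(OCc3ccccc3)c1C(=O)O[C@@H](C)[C@@H]2OCOCc6ccccc6 | intermediate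
34 | CNP0086623.4: 12-membered dilactone of 6-[(1R,2S)-1,2-dihydroxypropyl]-2,4-dihydroxy-3-methoxybenzoic acid (ring A) and 6-[(1R,2R)-1,2-dihydroxypropyl]-2,4,5-trihydroxy-3-methoxybenzoic acid (ring B), each carboxyl esterifying O-2 of the other unit's chain | COc1c(O)cc2c(c1O)C(=O)O[C@H](C)[C@H](O)c1c(O)c(O)c(OC)c(O)c1C(=O)O[C@@H](C)[C@@H]2O | target

## Step count and risks

Total: 21 steps. Longest linear sequence: 14 steps (1–4, 8–10, 12, 16–21).

**Step 8 (key step).** The cycloaddition at the β-branched ynoate may be slower than consumption of the diene by hydrolysis, silyl transfer or self-condensation, and the ketal may collapse incompletely. Fallback, from 8 back to 17: an Alder–Rickert sequence with a cyclic diene, which forms the same two ring bonds. Dimedone is converted by diazo transfer into 2-diazo-5,5-dimethylcyclohexane-1,3-dione F1. Rh2(OAc)4-catalysed O–H insertion into methanol gives 2-methoxy-5,5-dimethylcyclohexane-1,3-dione F2. One-step double silylation (TMSOTf, Et3N) gives 2-methoxy-5,5-dimethyl-1,3-bis(trimethylsilyloxy)cyclohexa-1,3-diene F3. Heating 8 with F3 gives bicyclo[2.2.2]octadiene F4, which extrudes 2-methylpropene by retro-Diels–Alder reaction to the bis(trimethylsilyl) ether F5; dilute acid then gives 17.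

**Step 16.** The benzyloxy group on the diene terminus is a donor that opposes the ketene-acetal polarisation and adds bulk, so the rate and the regiocontrol may erode. Only the (3Z) diene isomer reacts readily, on an ynoate that is by now valuable. Fallback, from 21 back to 30: cycloaddition of 21 with diene 14 as in step 8, through cycloadduct F6 and aryl silyl ether F7, gives the 5'-unsubstituted resorcylate F8. ON(SO3K)2 oxidises its free resorcinol ring at C5' to hydroxyquinone F9 (ring A, fully etherified, is inert). Na2S2O4 reduces F9 to the 2',4',5'-triol F10, and threefold benzylation (BnBr, K2CO3) rejoins the route at 30.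

**Step 20.** The C2' alkoxyphosphonium may be intercepted by the neighbouring B-ester carbonyl through a six-membered participation, may undergo β-elimination, or the reaction may run through the acyloxyphosphonium with retention. Oligomerisation competes if dilution is insufficient. Fallback, from 30 back to 33: activation is separated from ring closure. HF·pyridine on 30 gives alcohol F11, MsCl/Et3N gives mesylate F12, and Pd(PPh3)4/morpholine frees the acid F13. Cs2CO3 in DMF at high dilution then closes the ring by carboxylate displacement with inversion to 33.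

**Step 3.** Facial selectivity of the acetylide addition may be modest, which costs material in the first stereo-defining step. Fallback, from the mixture of 7 and its (4S,5S) epimer F14 back to 7: Dess–Martin oxidation gives ynone F15. Reagent-controlled reduction (oxazaborolidine-catalysed CBS reduction with the catalyst enantiomer that gives the anti alcohol) returns 7.

**Step 21.** Hydrogenolysis may go too far and cleave the substrate's own benzylic C–O bonds, the hemiformals may lose formaldehyde incompletely, or the freed benzylic hydroxyls may translactonise to phthalides if the medium drifts from neutral. Fallback, from 33 directly to 34: non-reductive Lewis-acid dealkylation with BCl3 and pentamethylbenzene in CH2Cl2 at −78 °C, then cold methanol quench; no new isolated compound.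

## Further compounds

F1 | step 8 | 2-diazo-5,5-dimethylcyclohexane-1,3-dione | CC1(C)CC(=O)C(=[N+]=[N-])C(=O)C1
F2 | step 8 | 2-methoxy-5,5-dimethylcyclohexane-1,3-dione | COC1C(=O)CC(C)(C)CC1=O
F3 | step 8 | 2-methoxy-5,5-dimethyl-1,3-bis(trimethylsilyloxy)cyclohexa-1,3-diene | COC1=C(O[Si](C)(C)C)CC(C)(C)C=C1O[Si](C)(C)C
F4 | step 8 | allyl 3-[(1R,2S)-1-(benzyloxymethoxy)-2-(tert-butyldimethylsilyloxy)propyl]-6-methoxy-8,8-dimethyl-1,5-bis(trimethylsilyloxy)bicyclo[2.2.2]octa-2,5-diene-2-carboxylate | C[C@H](O[Si](C)(C)C(C)(C)C)[C@H](OCOCc1ccccc1)C1=C(C(=O)OCC=C)C2(O[Si](C)(C)C)CC(C)(C)C1C(O[Si](C)(C)C)=C2OC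
F5 | step 8 | allyl 6-[(1R,2S)-1-(benzyloxymethoxy)-2-(tert-butyldimethylsilyloxy)propyl]-3-methoxy-2,4-bis(trimethylsilyloxy)benzoate | C[C@H](O[Si](C)(C)C(C)(C)C)[C@H](OCOCc1ccccc1)c1cc(O[Si](C)(C)C)c(OC)c(O[Si](C)(C)C)c1C(=O)OCC=C
F6 | step 16 | cyclohexa-1,4-diene cycloadduct of 21 and 14 | C[C@H](O[Si](C)(C)C(C)(C)C)[C@H](OCOCc1ccccc1)C1=C(C(=O)O[C@@H](C)[C@H](OCOCc2ccccc2)c2cc(OCc3ccccc3)c(OC)c(OCc3ccccc3)c2C(=O)OCC=C)C(OC)(O[Si](C)(C)C)C(OC)=C(O[Si](C)(C)C)C1
F7 | step 16 | 4'-O-trimethylsilyl ether of F8 | C[C@H](O[Si](C)(C)C(C)(C)C)[C@H](OCOCc1ccccc1)c1cc(O[Si](C)(C)C)c(OC)c(O)c1C(=O)O[C@@H](C)[C@H](OCOCc1ccccc1)c1cc(OCc2ccccc2)c(OC)c(OCc2ccccc2)c1C(=O)OCC=C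
F8 | step 16 | (1R,2S)-1-[2-(allyloxycarbonyl)-3,5-bis(benzyloxy)-4-methoxyphenyl]-1-(benzyloxymethoxy)propan-2-yl 6-[(1R,2S)-1-(benzyloxymethoxy)-2-(tert-butyldimethylsilyloxy)propyl]-2,4-dihydroxy-3-methoxybenzoate | C[C@H](O[Si](C)(C)C(C)(C)C)[C@H](OCOCc1ccccc1)c1cc(O)c(OC)c(O)c1C(=O)O[C@@H](C)[C@H](OCOCc1ccccc1)c1cc(OCc2ccccc2)c(OC)c(OCc2ccccc2)c1C(=O)OCC=C
F9 | step 16 | hydroxyquinone of F8 (ring B as 4-hydroxy-3-methoxy-2,5-dioxocyclohexa-3,6-diene carrying the ester at C1 and the chain at C6) | C[C@H](O[Si](C)(C)C(C)(C)C)[C@H](OCOCc1ccccc1)C1=C(C(=O)O[C@@H](C)[C@H](OCOCc2ccccc2)c2cc(OCc3ccccc3)c(OC)c(OCc3ccccc3)c2C(=O)OCC=C)C(=O)C(OC)=C(O)C1=O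
F10 | step 16 | 2',4',5'-trihydroxy analogue of 29 (5'-OH in place of 5'-OBn) | C[C@H](O[Si](C)(C)C(C)(C)C)[C@H](OCOCc1ccccc1)c1c(O)c(O)c(OC)c(O)c1C(=O)O[C@@H](C)[C@H](OCOCc1ccccc1)c1cc(OCc2ccccc2)c(OC)c(OCc2ccccc2)c1C(=O)OCC=C
F11 | step 20 | 30 with free O-2' hydroxyl (allyl ester retained) | C[C@H](O)[C@H](OCOCc1ccccc1)c1c(OCc2ccccc2)c(OCc2ccccc2)c(OC)c(OCc2ccccc2)c1C(=O)O[C@@H](C)[C@H](OCOCc1ccccc1)c1cc(OCc2ccccc2)c(OC)c(OCc2ccccc2)c1C(=O)OCC=C
F12 | step 20 | O-2' methanesulfonate of F11 | C[C@H](OS(C)(=O)=O)[C@H](OCOCc1ccccc1)c1c(OCc2ccccc2)c(OCc2ccccc2)c(OC)c(OCc2ccccc2)c1C(=O)O[C@@H](C)[C@H](OCOCc1ccccc1)c1cc(OCc2ccccc2)c(OC)c(OCc2ccccc2)c1C(=O)OCC=C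
F13 | step 20 | O-2' methanesulfonate of seco acid 32 | C[C@H](OS(C)(=O)=O)[C@H](OCOCc1ccccc1)c1c(OCc2ccccc2)c(OCc2ccccc2)c(OC)c(OCc2ccccc2)c1C(=O)O[C@@H](C)[C@H](OCOCc1ccccc1)c1cc(OCc2ccccc2)c(OC)c(OCc2ccccc2)c1C(=O)O
F14 | step 3 | allyl (4S,5S)-5-(tert-butyldimethylsilyloxy)-4-hydroxyhex-2-ynoate | C[C@H](O[Si](C)(C)C(C)(C)C)[C@@H](O)C#CC(=O)OCC=C
F15 | step 3 | allyl (5S)-5-(tert-butyldimethylsilyloxy)-4-oxohex-2-ynoate | C[C@H](O[Si](C)(C)C(C)(C)C)C(=O)C#CC(=O)OCC=C
F0 | step 21 | none | none
A1 | alternative 1 | 5-bromo-2-methoxy-1,3-bis(methoxymethoxy)benzene | COCOc1cc(Br)cc(OCOC)c1OC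
A2 | alternative 1 | 3-methoxy-2,4-bis(methoxymethoxy)-6-[(E)-prop-1-enyl]benzoic acid | C/C=C/c1cc(OCOC)c(OC)c(OCOC)c1C(=O)O
A3 | alternative 2 | aryl iodide seco alcohol: (1R,2R)-1-[2,3,5-tris(benzyloxy)-6-iodo-4-methoxyphenyl]-1-(tert-butyldimethylsilyloxy)propan-2-yl 2,4-bis(benzyloxy)-6-[(1R,2S)-1-(tert-butyldimethylsilyloxy)-2-hydroxypropyl]-3-methoxybenzoate | COc1c(OCc3ccccc3)cc([C@@H](O[Si](C)(C)C(C)(C)C)[C@H](C)O)c(c1OCc3ccccc3)C(=O)O[C@H](C)[C@H](O[Si](C)(C)C(C)(C)C)c1c(OCc3ccccc3)c(OCc3ccccc3)c(OC)c(OCc3ccccc3)c1I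
A4 | alternative 2 | protected 12-membered dilactone (five benzyl ethers, two tert-butyldimethylsilyl ethers) | COc1c(OCc3ccccc3)cc2c(c1OCc3ccccc3)C(=O)O[C@H](C)[C@H](O[Si](C)(C)C(C)(C)C)c1c(OCc3ccccc3)c(OCc3ccccc3)c(OC)c(OCc3ccccc3)c1C(=O)O[C@@H](C)[C@@H]2O[Si](C)(C)C(C)(C)C
A5 | alternative 3 | 4-hydroxy-2,3-dimethoxy-4-{1-[(4R,5R)-2,2,5-trimethyl-1,3-dioxolan-4-yl]ethenyl}cyclobut-2-en-1-one | COC1=C(OC)C(O)(C(=C)[C@H]2OC(C)(C)O[C@@H]2C)C1=O
A6 | alternative 3 | 2,3-dimethoxy-5-[(4R,5R)-2,2,5-trimethyl-1,3-dioxolan-4-yl]benzene-1,4-diol | COc1c(O)cc([C@H]2OC(C)(C)O[C@@H]2C)c(O)c1OC
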